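The ochre run was charged richer than the green one, yet it came to rest with more of its Qa unreacted, 38.8% against 30.9%, whereas a one-to-one equilibrium ends at the same percentage at any charge.

| flask | Qa | remark | time |
|---|---|---|---|
| green | 0.12 M | run made earlier |  |
| ochre | 0.19 M | run made earlier |  |
| flask | 0.25 M |  | 30 min |

| run | time / min | Qa / % | Qc / % | Qd / % |
|---|---|---|---|---|
| green | 3.00 | 57.6 | 23.4 | 19.3 |
| green | 4.00 | 49.5 | 25.7 | 25.0 |
| green | 6.00 | 40.6 | 28.3 | 31.4 |
| green | 10.0 | 33.9 | 30.5 | 36.0 |
| green | 15.0 | 32.2 | 31.2 | 37.3 |
| green | 25.0 | 30.6 | 31.7 | 37.4 |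
| green | 40.0 | 30.9 | 31.4 | 37.4 |
| ochre | 5.00 | 47.7 | 25.4 | 26.7 |
| ochre | 10.0 | 40.3 | 27.3 | 32.4 |
| ochre | 15.0 | 39.2 | 27.8 | 32.9 |
| ochre | 20.0 | 38.9 | 28.1 | 33.1 |
| ochre | 25.0 | 38.8 | 27.6 | 33.1 |
| ochre | 30.0 | 39.1 | 27.9 | 33.0 |
| ochre | 40.0 | 38.8 | 27.9 | 33.0 |

(readings scatter by 0.3 percentage points)

- which holds at 30 min: what has brought the reaction to rest, or that it has not come to rest (forward and back rates have come level / it is still moving / all of Qa has reacted)
- conversion of Qa at 30 min
- amount of Qc at 30 min, in percent of the Qa charged
- amount of Qd at 30 min, in percent of the Qa charged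

- candidate steps: Qc <-> Qd; Qa <-> Qc + Qb
- the reaction counts as stopped when no species that holds the Qa changes by six tenths of a point or more over the second half of the time

I cleared this up by counting what each Qa gave: one Qb, so c(Qb) was the charge times the share in Qc plus Qd. The number to watch is then the plateau quotient c(Qc)·c(Qb)/c(Qa), the equilibrium constant as read: ochre read 0.0832 M and green 0.0839 M. The charge stands once more above the line than below it, so the richer ochre charge ended at the lower conversion.

The ochre plateau also gave the ratio of Qd to Qc, 1.18. With x the fraction converted, x squared over the fraction left equals the quotient times (one plus that ratio) over the charge, which for the flask is 0.726. For the flask I got a conversion of 56.3%, Qc 25.8% and Qd 30.5%.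

Ochre's excess of Qa over its plateau shrank with a half-life of about 1.95 min, so at that pace the flask's 30 min holds about 15.4 half-lives.

The forecast, which differs from mine in conversion and Qd, said forward and back rates have come level, with 56.4%, 25.8% and 30.6%, and held of the two runs: “The agreement means these are true equilibria, not stalling.”

The flask gave forward and back rates have come level, with 56.4%, 25.6% and 30.8%.

    Qc ⇌ Qd (K = 1.20, k = 0.0140 /s)
    Qa ⇌ Qc + Qb (K = 0.0830 M, k = 0.00340 /s)

The half-life of Qa by the forward rate of its path to Qc + Qb alone was 3.4 min, short against the 30 min, and by 15.0 min that step had behind it 99.8% of its turnover up to 30 min; the flask's own quotient came to 0.0830 M, beside the 0.0832 M read from ochre. Carried to the neighbour charged with 1.0 M, the ochre quotient gave a conversion of 0.182 on the right-hand side and so 34.5%, and that neighbour stood at 34.6%.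

(The data were generated by integration on assumed constants; the scatter is artificial.)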